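## The problem

Compound 11 is a flavone: a 4H-chromen-4-one (rings A and C) with a 2,3,4,5-tetramethoxyphenyl ring B on C2, a methoxyl on C7 and a free hydroxyl on C5 that is hydrogen-bonded to the C4 carbonyl. It has no stereocentre and no hindered axis, so the task is one of connectivity and of telling six aryl oxygens apart: five end as methyl ethers and one (O5) as a phenol. That pattern is best bought with the building blocks, because a late demethylation would have to pick one methoxyl out of six. Ring B is crowded, since its C2' methoxyl flanks the bond to C2, so the C2–C1' bond is easier to bring in at the acyl level than by coupling onto a finished chromone. The groups that limit the reagents are the pyranone ring (opened at C2 by hot hydroxide or alkoxide), the aryl methyl ethers (cleaved by strong Lewis acids) and the two electron-rich benzene rings (open to electrophilic halogenation and oxidation). The feature to exploit is the C2=C3 double bond of ring C: C3 is the α-carbon of an aryl ketone (C4, on ring A), and C2 is at the carboxylic acid oxidation level and already carries O1 and ring B. This is the pattern of a phenacyl phosphorus ylide next to an aryl ester. In addition, C4a is flanked by two oxygens (O1 on C8a, O5 on C5) that are equivalent in a 2,6-dioxygenated 4-methoxyacetophenone, so one acyl group can supply C2 on one side and protect O5 on the other.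

## Retrosynthesis

**11 from 10.** The last cut is the ester C–O bond on O5, which leads back to the 5-O-(2,3,4,5-tetramethoxybenzoyl) ester 10. An acyl group on O5 is preferred to an ether because it is not installed separately: it is the twin of the acyl group that becomes C2. An ester on a phenol chelated to C4=O is also unusually easy to remove, without Lewis acid or hydrogenolysis. 10 is no simpler in skeleton than 11. The forward step only has to be a mild methanolysis that leaves the pyranone and five methyl ethers alone.

**10 from 9.** The C2=C3 double bond is cut to the keto-stabilised ylide 9, in which C3 is the ylide carbon and C2 is the carbonyl carbon of an ortho aryl ester. The neighbouring cuts are weaker for this target: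
- O1–C2 (cyclodehydration of a 1,3-diketone) needs a strongly basic acyl migration followed by strong acid.
- C2–C1' (cross-coupling on a 2-halochromone) needs an ortho-methoxylated, protodeboronation-prone ring B metal species.
- C4–C4a (acylation of ring A) raises a regiochemical question on a 3,5-dioxygenated anisole.

The chosen cut keeps O1–C2 as an ordinary ester bond, and forms the only new C–C bond of ring C in the same event that closes the ring, without acid or base. 9 has no ring C and is built from symmetrical pieces. The forward reaction must olefinate an ester carbonyl with a stabilised ylide, which is realistic only intramolecularly, and must outrun acyl transfer to carbon.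

**9 from 8, 7 and 6.** The P=C bond is cut to the phosphonium salt 8, the C–P bond to the bromomethyl ketone 7, and the C–Br bond to the methyl ketone 6. Only the acetyl methyl group needs functionalising. Building the ylide the other way, by acylating a non-stabilised methylene ylide with a ring A benzoic acid derivative, would put a strong base next to two aryl esters. Each precursor is one functional group simpler. Two things are asked of the forward steps:
- The bromination must choose the methyl ketone over three electron-rich rings.
- Ylide formation must use a base too weak to make a ketone enolate, which would trigger Baker–Venkataraman acyl migration. Carbonate suffices for a (2-oxoalkyl)phosphonium salt.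

Acylation is placed before bromination because the esters lower the electron density of ring A. They also remove the free phenols, which would otherwise close onto the bromomethyl ketone to give a benzofuranone.

**6 from 5 and 4.** Both ester C–O bonds are cut to commercial 1-(2,6-dihydroxy-4-methoxyphenyl)ethanone 5 and two equivalents of acid chloride 4. 5 already holds C4, C3 and the whole oxygen pattern of ring A, with O7 methylated and the two other oxygens free and equivalent. No selectivity is needed, only complete acylation of two chelated, flanked phenols.

**4 from 3 and 1.** The acid chloride goes back to 2,3,4,5-tetramethoxybenzoic acid 3, and the aryl–carboxyl bond is cut to 1,2,3,4-tetramethoxybenzene 1 through aryllithium 2. The two ring hydrogens of 1 are equivalent and each is ortho to a methoxyl, so directed lithiation and carboxylation can give only one acid. An electrophilic formylation and oxidation would also work but costs a step.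

## Roads not taken

Alternative 1: Ring B is taken apart at C5'–C6', C1'–C2' and C2'–C3'. The pieces are the chromium carbene complex (CO)5Cr=C(OMe)C(OMe)=CHOMe A2, one of its CO ligands, and 2-ethynyl-5,7-dimethoxychromen-4-one A3. In the forward sense a Dötz benzannulation would join them to 2-(2-hydroxy-3,4,5-trimethoxyphenyl)-5,7-dimethoxychromen-4-one A1. Methylation of the new phenol and chelation-directed cleavage of the 5-O-methyl group with BCl3 would follow.
- Merits: it is convergent. Alkyne insertion with a terminal alkyne reliably places the large substituent next to the new phenol. Ring C is in place beforehand, so no ring-closure selectivity arises.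
- Weak points: it builds a benzene ring whose oxygen pattern can be bought as 1. It needs stoichiometric chromium. A2 is no stock item and would have to be made from a lithiated enol ether, Cr(CO)6 and a methylating agent. The alkyne of A3 is conjugated to the chromone and open to nucleophiles. The electron-rich 4-methoxyphenol product oxidises easily. Two more steps are needed, one being the removal of one methyl group out of six.
- Comparison: this road is better if ring B were to be varied late or if the 2'-oxygen had to stay free. The chosen plan has nothing to set against that except that neither is needed here. In length, waste and certainty of each step the chosen plan is ahead.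

Alternative 2: Rings A and C are cut together, at C4a–C8a and O1–C2, back to 4-hydroxy-6-[2-oxo-4-(2,3,4,5-tetramethoxyphenyl)but-3-yn-1-yl]pyran-2-one A5. In the forward sense Mg(OMe)2 would open the lactone, the freed chain would fold by Claisen condensation to ring A, and a ring A phenoxide would add to the ynone to close ring C. The product is 5,7-dihydroxy-2-(2,3,4,5-tetramethoxyphenyl)chromen-4-one A4, and selective methylation of the unchelated 7-hydroxyl would finish the synthesis.
- Merits: two rings form in one operation without protecting groups, and the closing 7-O-methylation is well precedented for 5,7-dihydroxyflavones.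
- Weak points: the ynone must survive methoxide, which adds readily to such acceptors. The chain can fold in more than one way. The phenoxide can close 5-exo to an aurone instead of 6-endo. A5 must first be assembled by acylating a pyrone dianion with an arylpropiolate.
- Comparison: if A5 were available in two or three steps this road could be shorter, and it is more elegant in ring construction. Against that the chosen plan sets the fact that ring A can be bought with the correct methylation, and that each of its steps has one task and one likely outcome.

Alternative 3: Ring C is cut at O1–C8a. The precursor is 1-(2,6-difluoro-4-methoxyphenyl)-3-(2,3,4,5-tetramethoxyphenyl)propane-1,3-dione A7, from Claisen condensation of 1-(2,6-difluoro-4-methoxyphenyl)ethanone A8 with an ester of acid 3. In the forward sense the enolate oxygen would displace one ortho fluoride (K2CO3, DMF) to give 5-fluoro-7-methoxy-2-(2,3,4,5-tetramethoxyphenyl)chromen-4-one A6, whose fluorine must then be exchanged for hydroxyl.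
- Merits: the ring closure is a robust anionic reaction. The two fluorines are equivalent, so no regiochemistry arises. Only one equivalent of the ring B acid is used and no phosphine oxide is produced. In atom economy this road is better, and in step count it is about equal.
- Weak points: the fluoride to be displaced is activated only by a ketone that is present as an enolate and has a para methoxyl. The second substitution at C5 of A6 needs an oxygen nucleophile on a finished chromone, where hydroxide and alkoxides can attack C2, so a two-step detour through a benzyl ether is likely. A8 is a speciality chemical.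
- Comparison: the chosen plan has the C5 oxygen in place from the first ring A building block and ends with a room-temperature methanolysis. No nucleophilic substitution is ever attempted on the chromone.

Key step: step 7

## Route

Remark on the chemistry: acid 3 is treated as a compound to be made, not bought; the target has no stereogenic element, so no step sets configuration.

Step 1
Reactants: 1 1,2,3,4-tetramethoxybenzene
Product: 3 2,3,4,5-tetramethoxybenzoic acid, via (2,3,4,5-tetramethoxyphenyl)lithium 2 (not isolated)
Conditions: n-BuLi, TMEDA, THF, 0 °C; then CO2, −78 °C to rt; aq. HCl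
Reagents that add atoms: carbon dioxide, O=C=O
Why: Methoxy-directed ortho-lithiation followed by carboxylation; the two ring C–H bonds of 1 are equivalent and each is ortho to a methoxyl, so only aryllithium 2 can form, and adding it to excess CO2 suppresses diaryl ketone formation.

Step 2
Reactants: 3 2,3,4,5-tetramethoxybenzoic acid
Product: 4 2,3,4,5-tetramethoxybenzoyl chloride
Conditions: (COCl)2, cat. DMF, CH2Cl2, 0 °C to rt
Reagents that add atoms: oxalyl chloride, O=C(Cl)C(=O)Cl
Why: Standard acid chloride formation through the DMF-derived chloroiminium catalyst; the by-products are gases, no Lewis acid is present that could touch the methyl ethers, and the crude chloride is used directly.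

Step 3
Reactants: 5 1-(2,6-dihydroxy-4-methoxyphenyl)ethanone; 4 2,3,4,5-tetramethoxybenzoyl chloride (2.3 equiv)
Product: 6 2-acetyl-5-methoxy-1,3-phenylene bis(2,3,4,5-tetramethoxybenzoate)
Conditions: pyridine, cat. DMAP, CH2Cl2, 0 °C to rt
Reagents that add atoms: none
Why: DMAP-catalysed O-acylation of both phenols through the acylpyridinium ion, as in the classical double aroylation of 2,6-dihydroxyacetophenones; pyridine is too weak a base to enolise the ketone, so no Baker–Venkataraman migration is expected.

Step 4
Reactants: 6 2-acetyl-5-methoxy-1,3-phenylene bis(2,3,4,5-tetramethoxybenzoate)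
Product: 7 2-(bromoacetyl)-5-methoxy-1,3-phenylene bis(2,3,4,5-tetramethoxybenzoate)
Conditions: CuBr2 (2.1 equiv), EtOAc/CHCl3, reflux
Reagents that add atoms: CuBr2, Br[Cu]Br
Why: Side-chain bromination of an aryl methyl ketone with CuBr2 in refluxing ethyl acetate/chloroform, which goes through the copper-bound enol and is known to spare electron-rich rings that free bromine would attack; two equivalents of divalent copper are reduced to insoluble CuBr, and the aryl esters tolerate the HBr that leaves the boiling solvent.

Step 5
Reactants: 7 2-(bromoacetyl)-5-methoxy-1,3-phenylene bis(2,3,4,5-tetramethoxybenzoate)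
Product: 8 {2-[4-methoxy-2,6-bis(2,3,4,5-tetramethoxybenzoyloxy)phenyl]-2-oxoethyl}triphenylphosphonium bromide
Conditions: PPh3, toluene, rt
Reagents that add atoms: triphenylphosphine, c1ccc(cc1)P(c1ccccc1)c1ccccc1
Why: SN2 quaternisation of PPh3 by a primary α-keto bromide under neutral conditions; the salt is expected to crystallise from toluene, which removes it from further reaction.

Step 6
Reactants: 8 {2-[4-methoxy-2,6-bis(2,3,4,5-tetramethoxybenzoyloxy)phenyl]-2-oxoethyl}triphenylphosphonium bromide
Product: 9 5-methoxy-2-[(triphenyl-λ5-phosphanylidene)acetyl]-1,3-phenylene bis(2,3,4,5-tetramethoxybenzoate)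
Conditions: aq. Na2CO3, CH2Cl2, 0 °C to rt
Reagents that add atoms: none
Why: Deprotonation of a (2-oxoalkyl)phosphonium salt to its keto-stabilised ylide, for which carbonate is basic enough; no ketone enolate is formed, the cold two-phase medium keeps the aryl esters away from hydroxide, and the ylide is isolated from the organic layer.

Step 7
Reactants: 9 5-methoxy-2-[(triphenyl-λ5-phosphanylidene)acetyl]-1,3-phenylene bis(2,3,4,5-tetramethoxybenzoate)
Product: 10 7-methoxy-4-oxo-2-(2,3,4,5-tetramethoxyphenyl)-4H-chromen-5-yl 2,3,4,5-tetramethoxybenzoate
Conditions: toluene, reflux, N2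
Reagents that add atoms: none
Why: Intramolecular Wittig olefination of an ester carbonyl: the ylide carbon (future C3) adds to the carbonyl carbon of a flanking aryl ester (future C2), the betaine closes to an oxaphosphetane fused to the new ring, and syn-cycloreversion expels triphenylphosphine oxide to leave C2=C3. The closest known reaction type is the thermal cyclisation of (2-acyloxyphenacylidene)triphenylphosphoranes to chromones and flavones. Ring C closes as a six-membered ring by 6-exo-trig attack on the ester C=O, whose oxygen stays outside the ring and leaves with phosphorus, while the O1–C2 bond is already present as the ester linkage. No stereocentre is formed, and because the two ester groups are related by the local symmetry of ring A, either one gives the same product. The selectivity needed is olefination over O-to-C acyl transfer (collapse of the tetrahedral adduct with loss of the ring A phenoxide) and over intermolecular reaction. The substrate favours olefination because the 2,6-disubstituted aryl ketone is twisted out of the ylide plane, which holds an ester carbonyl over the π lobe of the ylide carbon, and because base-free, non-polar toluene offers a departing phenoxide no stabilisation while P–O bond formation drives the collapse. The second ester is inert once the ylide is consumed and keeps O5 masked, so no free phenol is present to protonate the ylide.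

Step 8
Reactants: 10 7-methoxy-4-oxo-2-(2,3,4,5-tetramethoxyphenyl)-4H-chromen-5-yl 2,3,4,5-tetramethoxybenzoate
Product: 11 5-hydroxy-7-methoxy-2-(2,3,4,5-tetramethoxyphenyl)-4H-chromen-4-one
Conditions: K2CO3, MeOH/THF, rt; then aq. NH4Cl
Reagents that add atoms: none
Why: Methanolysis (transesterification) of an aryl ester whose aryloxide leaving group is stabilised by the neighbouring C4 carbonyl, so the 5-O-aroyl group should leave at room temperature, well below the conditions that open a pyranone; the methyl ethers are untouched and the acyl group is released as its methyl ester.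

## Compound list

1 | 1,2,3,4-tetramethoxybenzene | COc1ccc(OC)c(OC)c1OC | starting material
2 | (2,3,4,5-tetramethoxyphenyl)lithium | [Li]c1cc(OC)c(OC)c(OC)c1OC | intermediate (not isolated)
3 | 2,3,4,5-tetramethoxybenzoic acid | COc1cc(C(=O)O)c(OC)c(OC)c1OC | intermediate
4 | 2,3,4,5-tetramethoxybenzoyl chloride | COc1cc(C(=O)Cl)c(OC)c(OC)c1OC | intermediate
5 | 1-(2,6-dihydroxy-4-methoxyphenyl)ethanone | CC(=O)c1c(O)cc(OC)cc1O | starting material
6 | 2-acetyl-5-methoxy-1,3-phenylene bis(2,3,4,5-tetramethoxybenzoate) | COc1cc(OC(=O)c2cc(OC)c(OC)c(OC)c2OC)c(C(C)=O)c(OC(=O)c2cc(OC)c(OC)c(OC)c2OC)c1 | intermediate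
7 | 2-(bromoacetyl)-5-methoxy-1,3-phenylene bis(2,3,4,5-tetramethoxybenzoate) | COc1cc(OC(=O)c2cc(OC)c(OC)c(OC)c2OC)c(C(=O)CBr)c(OC(=O)c2cc(OC)c(OC)c(OC)c2OC)c1 | intermediate
8 | {2-[4-methoxy-2,6-bis(2,3,4,5-tetramethoxybenzoyloxy)phenyl]-2-oxoethyl}triphenylphosphonium bromide | [Br-].COc1cc(OC(=O)c2cc(OC)c(OC)c(OC)c2OC)c(C(=O)C[P+](c2ccccc2)(c2ccccc2)c2ccccc2)c(OC(=O)c2cc(OC)c(OC)c(OC)c2OC)c1 | intermediate
9 | 5-methoxy-2-[(triphenyl-λ5-phosphanylidene)acetyl]-1,3-phenylene bis(2,3,4,5-tetramethoxybenzoate) | COc1cc(OC(=O)c2cc(OC)c(OC)c(OC)c2OC)c(C(=O)C=P(c2ccccc2)(c2ccccc2)c2ccccc2)c(OC(=O)c2cc(OC)c(OC)c(OC)c2OC)c1 | intermediate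
10 | 7-methoxy-4-oxo-2-(2,3,4,5-tetramethoxyphenyl)-4H-chromen-5-yl 2,3,4,5-tetramethoxybenzoate | COc1cc(OC(=O)c2cc(OC)c(OC)c(OC)c2OC)c2c(=O)cc(-c3cc(OC)c(OC)c(OC)c3OC)oc2c1 | intermediate
11 | 5-hydroxy-7-methoxy-2-(2,3,4,5-tetramethoxyphenyl)-4H-chromen-4-one | COc1cc(O)c2c(=O)cc(-c3cc(OC)c(OC)c(OC)c3OC)oc2c1 | target

## Step count and risk

Total step count: 8. Longest linear sequence: 8 steps (1 to 3, 4, 6, 7, 8, 9, 10 and 11; 5 enters at step 3).

**Step 7 (key step).** The most likely failure is acyl migration from oxygen to the ylide carbon in place of olefination. The tetrahedral adduct can lose the ring A phenoxide, which sits ortho to a carbonyl and is a fair leaving group. The ester carbonyl is also hindered by the ortho methoxyl of ring B and made less electrophilic by four donor groups, so the productive collapse may be slow. The fallback gives up the C2=C3 closure and sets out from 6: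
- Baker–Venkataraman rearrangement (LiN(SiMe3)2, THF, −78 °C to rt) would move one aroyl group to the ketone α-carbon. The product is the 1,3-diketone 3-hydroxy-5-methoxy-2-[3-oxo-3-(2,3,4,5-tetramethoxyphenyl)propanoyl]phenyl 2,3,4,5-tetramethoxybenzoate F1.
- Acid-catalysed cyclodehydration (cat. H2SO4, AcOH, warm) would then close ring C at O1–C2, and the route is rejoined at 10.

**Step 4.** The most likely failure is bromination of a ring instead of the side chain, at the ring A positions flanking the 4-methoxyl or at the lone CH of a tetramethoxybenzoyl ring, or a second bromination of the methyl group. Enolisation of the twisted, 2,6-disubstituted ketone is slow, which gives electrophilic bromine time to find the arenes. The fallback avoids electrophilic halogen and sets out from 6: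
- α-Sulfonyloxylation with hydroxy(tosyloxy)iodobenzene, PhI(OH)OTs, in MeCN at reflux would give 5-methoxy-2-{[(4-methylphenyl)sulfonyloxy]acetyl}-1,3-phenylene bis(2,3,4,5-tetramethoxybenzoate) F2.
- PPh3 in warm MeCN would displace the tosylate to give {2-[4-methoxy-2,6-bis(2,3,4,5-tetramethoxybenzoyloxy)phenyl]-2-oxoethyl}triphenylphosphonium 4-methylbenzenesulfonate F3.
- Aqueous Na2CO3 in CH2Cl2 would deprotonate F3, and the route is rejoined at 9.

**Step 3.** The most likely failure is a stall after the first acylation. The remaining phenol is hydrogen-bonded to the ketone and flanked by a bulky acyl group, and the acid chloride itself carries an ortho methoxyl. The fallback accepts the mono-ester and sets out from 5 and one equivalent of 4, which should give 2-acetyl-3-hydroxy-5-methoxyphenyl 2,3,4,5-tetramethoxybenzoate F4. The chelated phenol is then left free through the same sequence: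
- CuBr2 bromination to 2-(bromoacetyl)-3-hydroxy-5-methoxyphenyl 2,3,4,5-tetramethoxybenzoate F5.
- PPh3 to {2-[2-hydroxy-4-methoxy-6-(2,3,4,5-tetramethoxybenzoyloxy)phenyl]-2-oxoethyl}triphenylphosphonium bromide F6.
- Aqueous Na2CO3 to 3-hydroxy-5-methoxy-2-[(triphenyl-λ5-phosphanylidene)acetyl]phenyl 2,3,4,5-tetramethoxybenzoate F7.
- Heating F7 in toluene closes ring C and gives the target directly, so the route is rejoined at 11 and step 8 is not needed.

The price is a more electron-rich ring A during the bromination.

**Step 1.** The most likely failure is incomplete metalation, or further reaction of the aryllithium with the lithium carboxylate to a diaryl ketone. The tetra-oxygenated aryllithium is aggregated and can be slow to form and slow to be quenched. The fallback replaces deprotonation by electrophilic substitution and sets out from 1: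
- Vilsmeier–Haack formylation (POCl3, DMF) at the only free ring position type should give 2,3,4,5-tetramethoxybenzaldehyde F8.
- Pinnick oxidation (NaClO2, NaH2PO4, 2-methyl-2-butene, t-BuOH/H2O) returns to the route at 3.

## Further compounds

F1 | step 7 | 3-hydroxy-5-methoxy-2-[3-oxo-3-(2,3,4,5-tetramethoxyphenyl)propanoyl]phenyl 2,3,4,5-tetramethoxybenzoate | COc1cc(O)c(C(=O)CC(=O)c2cc(OC)c(OC)c(OC)c2OC)c(OC(=O)c2cc(OC)c(OC)c(OC)c2OC)c1
F2 | step 4 | 5-methoxy-2-{[(4-methylphenyl)sulfonyloxy]acetyl}-1,3-phenylene bis(2,3,4,5-tetramethoxybenzoate) | COc1cc(OC(=O)c2cc(OC)c(OC)c(OC)c2OC)c(C(=O)COS(=O)(=O)c2ccc(C)cc2)c(OC(=O)c2cc(OC)c(OC)c(OC)c2OC)c1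
F3 | step 4 | {2-[4-methoxy-2,6-bis(2,3,4,5-tetramethoxybenzoyloxy)phenyl]-2-oxoethyl}triphenylphosphonium 4-methylbenzenesulfonate | Cc1ccc(S(=O)(=O)[O-])cc1.COc1cc(OC(=O)c2cc(OC)c(OC)c(OC)c2OC)c(C(=O)C[P+](c2ccccc2)(c2ccccc2)c2ccccc2)c(OC(=O)c2cc(OC)c(OC)c(OC)c2OC)c1
F4 | step 3 | 2-acetyl-3-hydroxy-5-methoxyphenyl 2,3,4,5-tetramethoxybenzoate | COc1cc(O)c(C(C)=O)c(OC(=O)c2cc(OC)c(OC)c(OC)c2OC)c1
F5 | step 3 | 2-(bromoacetyl)-3-hydroxy-5-methoxyphenyl 2,3,4,5-tetramethoxybenzoate | COc1cc(O)c(C(=O)CBr)c(OC(=O)c2cc(OC)c(OC)c(OC)c2OC)c1
F6 | step 3 | {2-[2-hydroxy-4-methoxy-6-(2,3,4,5-tetramethoxybenzoyloxy)phenyl]-2-oxoethyl}triphenylphosphonium bromide | [Br-].COc1cc(O)c(C(=O)C[P+](c2ccccc2)(c2ccccc2)c2ccccc2)c(OC(=O)c2cc(OC)c(OC)c(OC)c2OC)c1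
F7 | step 3 | 3-hydroxy-5-methoxy-2-[(triphenyl-λ5-phosphanylidene)acetyl]phenyl 2,3,4,5-tetramethoxybenzoate | COc1cc(O)c(C(=O)C=P(c2ccccc2)(c2ccccc2)c2ccccc2)c(OC(=O)c2cc(OC)c(OC)c(OC)c2OC)c1
F8 | step 1 | 2,3,4,5-tetramethoxybenzaldehyde | COc1cc(C=O)c(OC)c(OC)c1OC
A1 | alternative 1 | 2-(2-hydroxy-3,4,5-trimethoxyphenyl)-5,7-dimethoxychromen-4-one | COc1cc(OC)c2c(=O)cc(-c3cc(OC)c(OC)c(OC)c3O)oc2c1
A2 | alternative 1 | pentacarbonyl{[(Z)-1,2-dimethoxyethenyl](methoxy)methylidene}chromium, (CO)5Cr=C(OMe)C(OMe)=CHOMe | CO/C=C(\OC)C(OC)=[Cr](=C=O)(=C=O)(=C=O)(=C=O)=C=O
A3 | alternative 1 | 2-ethynyl-5,7-dimethoxychromen-4-one | COc1cc(OC)c2c(=O)cc(C#C)oc2c1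
A4 | alternative 2 | 5,7-dihydroxy-2-(2,3,4,5-tetramethoxyphenyl)chromen-4-one | Oc1cc(O)c2c(=O)cc(-c3cc(OC)c(OC)c(OC)c3OC)oc2c1
A5 | alternative 2 | 4-hydroxy-6-[2-oxo-4-(2,3,4,5-tetramethoxyphenyl)but-3-yn-1-yl]pyran-2-one | COc1cc(C#CC(=O)Cc2cc(O)cc(=O)o2)c(OC)c(OC)c1OC
A6 | alternative 3 | 5-fluoro-7-methoxy-2-(2,3,4,5-tetramethoxyphenyl)chromen-4-one | COc1cc(F)c2c(=O)cc(-c3cc(OC)c(OC)c(OC)c3OC)oc2c1
A7 | alternative 3 | 1-(2,6-difluoro-4-methoxyphenyl)-3-(2,3,4,5-tetramethoxyphenyl)propane-1,3-dione | COc1cc(F)c(C(=O)CC(=O)c2cc(OC)c(OC)c(OC)c2OC)c(F)c1
A8 | alternative 3 | 1-(2,6-difluoro-4-methoxyphenyl)ethanone | CC(=O)c1c(F)cc(OC)cc1F
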